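5 questions came with 4 ways of running one charge: which set-up ends richest in open intermediate, and how much each holds.

| setting | Tuesday's | Sunday's | Friday's | theta | beta | alpha | zeta |
|---|---|---|---|---|---|---|---|
| starting material | 0.050 M | 0.050 M | 0.050 M | 0.050 M | 0.050 M (fed, over 30.0 h) | 0.050 M | 0.050 M |
| partner | 0.065 M | 0.033 M | 0.13 M | 0.0650 M | 0.0650 M | 0.0650 M (fed, over 30.0 h) | 0.0650 M |
| remark | run made earlier | run made earlier | run made earlier | everything together in a closed stirred flask, run for 30 h | all but starting material at the start; starting material goes in evenly over 30.0 h, the run ends at 30 h | all but partner at the start; partner goes in evenly over 30.0 h, the run ends at 30 h | a single well-mixed tank run continuously and read at steady state, 30 h in it on average |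
| time |  |  |  | 30 h | 30 h | 30 h |  |

- Tuesday's (time / h: open intermediate / %, target / %, starting material / %): 1.50: 15, 1, 82; 5.00: 39, 3, 57; 8.00: 47, 11, 45; 12.0: 54, 21, 30; 20.0: 51, 33, 12
- Sunday's (time / h: open intermediate / %, target / %, starting material / %): 2.00: 18, 1, 80; 6.00: 43, 2, 51; 12.0: 58, 12, 28; 15.0: 63, 13, 22; 25.0: 63, 26, 14
- Friday's (time / h: open intermediate / %, target / %, starting material / %): 5.00: 36, 9, 59; 10.0: 41, 22, 35; 15.0: 44, 37, 21; 20.0: 38, 47, 13; 25.0: 39, 57, 12

(each reading ± 1.5 percentage points)

- the stated concentrations are those of everything mixed, before any reaction; amounts are the same in each set-up
- the earlier runs were read with a standard deviation of 1.5 percentage points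
- the feed brings no volume worth counting
- the earlier runs were made in a closed, stirred flask

- the set-up with the highest amount of open intermediate at the outlet or at the end, in percent of the starting material put in ("none" if the first two lie within 2 percentage points) (theta / beta / alpha / zeta / none)
- amount of open intermediate at the outlet or at the end, in percent of the starting material put in, theta
- amount of open intermediate at the outlet or at the end, in percent of the starting material put in, beta
- amount of open intermediate at the outlet or at the end, in percent of the starting material put in, alpha
- amount of open intermediate at the outlet or at the end, in percent of the starting material put in, zeta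

I counted turnovers. Sunday's starting material read as a half-life of 6.18 h, back step included. Tuesday's target gain between 12.0 h and 20.0 h, set against the open intermediate held, read as a half-life of going on of 24.3 h, a rough reading from a difference. So 30 h gave making 4.86 turnovers and going on 1.24; I carried this turnover count, run time over a step's half-life. With making ahead of going on, I expected open intermediate to pile up. Friday's richer partner shortened going on to 11.0 h, or 2.74 turnovers, so I backed feeding partner slowly.

The forecast named alpha, at 58% (52% to 64%), against 44% for theta, 44% for beta and 37% for zeta, because “partner is scarce early, so the intermediate accumulates”.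

The flask gave alpha: 57.0%, against 47.3% in theta, 47.0% in beta and 40.7% in zeta, each inside the forecast's range.

    starting material ⇌ open intermediate (K = 12.0, k = 0.110 h⁻¹)
    partner → second intermediate (k = 0.360 h⁻¹)
    open intermediate + second intermediate → target (k = 0.950 L mol⁻¹ h⁻¹)
    2 second intermediate → homo product (k = 0.280 L mol⁻¹ h⁻¹)

In alpha at 30.0 h, open intermediate's half-life by going on to target was 22 h, longer than the 6.3 h of the forward step of making, and 25% of the going-on turnover lay behind it at 15.0 h. The count read from the runs rose from 1.24 on Tuesday to 2.74 on Friday with more partner, and the neighbour of alpha charged with 0.16 M of partner ended with 32.7% open intermediate and 60.0% target.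

Readings and results come from a simulation from invented constants; noise was put on by code.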